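**Plan**

Cuts: first C3–Br (late electrophilic bromination). Next the C2=C3 unsaturation (indole back to indoline) and N1–H (back to a methyl carbamate). Then C3a–C7a and C4–C5 together, and last N1–C2 (the butynyl arm) and C7–Br.
Feature: on the benzene ring, N1 is attached to C7a, the neighbouring C7 carries Br, and C5 (para to N1) carries the second Br. The edge C7a–C7–C6–C5 therefore matches the C3–C4–C5–C6 edge of a 3-amino-4,6-dibromopyridazine, and the two diazine nitrogens occupy the positions that C3a and C4 must fill.
Forward: a purchased pyridazine is brominated at C4, its amine is made into a carbamate, and the but-3-ynyl arm is attached. One thermolysis then closes the five-membered ring and the carbocycle together as dinitrogen leaves. Carbamate cleavage, dehydrogenation and C3 bromination finish the route.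
Stereochemistry: the target is flat and achiral. Only the bridgeheads of the transient cycloadduct are stereogenic, and they disappear with the dinitrogen.

Key step: step 4

Remark: 1, 3 and 5 are taken to be catalogue chemicals. Adduct 7 is drawn without wedges because it is racemic and transient.

**Step 1**
Reactants: 1 6-bromopyridazin-3-amine
Product: 2 4,6-dibromopyridazin-3-amine
Conditions: Br2 (1.2 equiv), NaHCO3 (2 equiv), MeOH, 0 °C to rt
Reagents that add atoms: bromine, BrBr
Why: Electrophilic aromatic bromination, in which the amino group is the only donor on the diazine and activates its ortho carbon C4 (C5 is meta to it), as is standard for 6-halopyridazin-3-amines, while NaHCO3 takes up the HBr.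

**Step 2**
Reactants: 2 4,6-dibromopyridazin-3-amine; 3 methyl chloroformate
Product: 4 methyl (4,6-dibromopyridazin-3-yl)carbamate
Conditions: NaN(SiMe3)2 (2.1 equiv), THF, −20 °C; then 3 (1.05 equiv), −20 to 0 °C; AcOH quench
Reagents that add atoms: none
Why: N-acylation of the preformed amide anion, the usual answer to a weakly nucleophilic amino-azine, in which the second equivalent of base removes the acidic N–H of the product as it forms and so blocks a second acylation.

**Step 3**
Reactants: 4 methyl (4,6-dibromopyridazin-3-yl)carbamate; 5 but-3-yn-1-ol
Product: 6 methyl but-3-yn-1-yl(4,6-dibromopyridazin-3-yl)carbamate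
Conditions: PPh3, DIAD (1.3 equiv each), THF, 0 °C to rt
Reagents that add atoms: none
Why: Mitsunobu N-alkylation, since the heteroaryl carbamate N–H is acidic enough to act as pronucleophile and the primary alkoxyphosphonium ion is displaced by SN2 without the base-induced elimination to vinylacetylene that troubles homopropargyl halides.

**Step 4**
Reactants: 6 methyl but-3-yn-1-yl(4,6-dibromopyridazin-3-yl)carbamate
Product: 8 methyl 5,7-dibromoindoline-1-carboxylate, via bridged diazabicyclooctatriene adduct 7 (not isolated)
Conditions: 1,3,5-triisopropylbenzene (0.02 M, degassed), BHT (cat.), 210–230 °C, Ar, sealed vessel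
Reagents that add atoms: none
Why: The electron-poor 1,2-diazine of 6 acts through C3 and C6 as the 4π partner and the unactivated terminal alkyne as the 2π partner in a concerted inverse-electron-demand [4+2] cycloaddition to bridged adduct 7, which at this temperature at once expels dinitrogen by retro-[4+2] cleavage, so the carbocycle forms already aromatic and no oxidant is needed. The closest known reaction type is the thermal intramolecular alkyne–pyridazine Diels–Alder reaction of N-acyl-N-(but-3-ynyl)pyridazin-3-amines, an established entry to N-acylindolines; only the 4,6-dibromo pattern is new here. The five-membered ring closes through the C3a–C7a bond in a 5-exo-dig sense along the N–CH2–CH2 tether, and the six-membered carbocycle closes by the cycloaddition itself, C3a–C7a and C4–C5 forming in the same event. No lasting stereocentre arises, because the two bridgeheads of 7 are fixed relative to each other by the cage and vanish when dinitrogen leaves. The selectivity required is regiochemical, and the three-atom tether secures it, since the internal alkyne carbon can reach only C3 and the terminal carbon is thereby delivered to C6, which places Br on C5 and C7 of the indoline. Reactivity is helped by three acceptors on the diene (two Br, one N-CO2Me), which depress its LUMO, and by the steric clash between C4–Br and the carbamate, which turns the nitrogen lone pair out of conjugation and holds the butynyl arm above the diazine face.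

**Step 5**
Reactants: 8 methyl 5,7-dibromoindoline-1-carboxylate
Product: 10 5,7-dibromoindoline, via potassium carbamate 9 (not isolated)
Conditions: KOH (6 equiv), MeOH/H2O, 80 °C
Reagents that add atoms: none
Why: Saponification of the carbamate, in which hydroxide adds to the carbonyl group, methoxide leaves, and salt 9 of the weakly basic dibromoindoline loses its carboxylate carbon as carbonate in the hot aqueous base, while unactivated aryl bromides are inert to KOH.

**Step 6**
Reactants: 10 5,7-dibromoindoline
Product: 11 5,7-dibromo-1H-indole
Conditions: DDQ (1.1 equiv), toluene, rt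
Reagents that add atoms: none
Why: Quinone dehydrogenation of an indoline, in which hydride abstraction from C2 assisted by the free nitrogen lone pair and proton loss from C3 create the aromatic pyrrole ring without touching either aryl bromide.

**Step 7**
Reactants: 11 5,7-dibromo-1H-indole
Product: 12 3,5,7-tribromo-1H-indole
Conditions: NBS (1.0 equiv), DMF, 0 °C, dark
Reagents that add atoms: N-bromosuccinimide, O=C1CCC(=O)N1Br
Why: Electrophilic aromatic substitution at C3, the most nucleophilic carbon of an N–H indole, under the standard conditions for 3-bromoindoles, with the two ring bromines damping further bromination.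

**Compound list**

1 | 6-bromopyridazin-3-amine | Nc1ccc(Br)nn1 | starting material
2 | 4,6-dibromopyridazin-3-amine | Nc1nnc(Br)cc1Br | intermediate
3 | methyl chloroformate | COC(=O)Cl | starting material
4 | methyl (4,6-dibromopyridazin-3-yl)carbamate | COC(=O)Nc1nnc(Br)cc1Br | intermediate
5 | but-3-yn-1-ol | C#CCCO | starting material
6 | methyl but-3-yn-1-yl(4,6-dibromopyridazin-3-yl)carbamate | COC(=O)N(CCC#C)c1nnc(Br)cc1Br | intermediate
7 | bridged adduct: 4,6-dibromo-2,3-diazabicyclo[2.2.2]octa-2,5,7-triene bearing an N(CO2Me)–CH2–CH2 bridge from C1 to C7 (racemic, not isolated) | COC(=O)N1CCC2=CC3(Br)C=C(Br)C12N=N3 | intermediate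
8 | methyl 5,7-dibromoindoline-1-carboxylate | COC(=O)N1CCc2cc(Br)cc(Br)c21 | intermediate
9 | potassium 5,7-dibromoindoline-1-carboxylate (not isolated) | [K+].[O-]C(=O)N1CCc2cc(Br)cc(Br)c21 | intermediate
10 | 5,7-dibromoindoline | Brc1cc(Br)c2c(c1)CCN2 | intermediate
11 | 5,7-dibromo-1H-indole | Brc1cc(Br)c2[nH]ccc2c1 | intermediate
12 | 3,5,7-tribromo-1H-indole | Brc1cc(Br)c2[nH]cc(Br)c2c1 | target

Total step count: 7. Longest linear sequence: 7 (1 to 12).

**Steps most likely to fail**

**Step 4.** The substrate may decay thermally before it cycloadds. The carbamate carbonyl oxygen could displace the neighbouring C4 bromide with loss of the methyl group, the alkyne could polymerise, or bond formation at the bromine-bearing C6 could be slow.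

The fallback keeps the same disconnection but leaves the C7 bromine out of the cycloaddition. It sets out from 1 and comes back at 10.
- Compound 1 is acylated with 3 as in step 2 to methyl (6-bromopyridazin-3-yl)carbamate F1.
- F1 is alkylated with 5 under Mitsunobu conditions to methyl but-3-yn-1-yl(6-bromopyridazin-3-yl)carbamate F2.
- Thermolysis in 1,3,5-triisopropylbenzene passes through the monobromo bridged adduct F3 and should give methyl 5-bromoindoline-1-carboxylate F4.
- KOH in aqueous MeOH cleaves F4, by way of potassium 5-bromoindoline-1-carboxylate F5, to 5-bromoindoline F6.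
- One equivalent of Br2 in AcOH/NaOAc then brominates C7, the only open position ortho or para to the free indoline nitrogen, and gives 10.

**Step 3.** Alkylation may drift from the carbamate nitrogen to ring nitrogen N2 or to the carbonyl oxygen. Alternatively, the hindered, weakly nucleophilic carbamate anion may fail to capture the alkoxyphosphonium ion.

The fallback makes the C3–N bond instead of the N–CH2 bond. It sets out from 5 and comes back at 6.
- A Mitsunobu reaction of 5 with phthalimide gives 2-(but-3-yn-1-yl)isoindoline-1,3-dione F7.
- Hydrazinolysis (Gabriel synthesis) of F7 gives but-3-yn-1-amine F8.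
- SNAr of F8 on commercial 3,6-dibromopyridazine (Brc1ccc(Br)nn1; K2CO3, DMSO, 100 °C), whose two halogen-bearing carbons are equivalent, gives 6-bromo-N-(but-3-yn-1-yl)pyridazin-3-amine F9.
- NBS in MeCN, a reagent to which an unactivated terminal alkyne is inert, brominates C4 ortho to the alkylamino group to give 4,6-dibromo-N-(but-3-yn-1-yl)pyridazin-3-amine F10.
- Deprotonation with NaN(SiMe3)2 and acylation with 3 gives 6.

**Step 2.** Double acylation may occur, or the amide anion may self-condense by displacing bromide in a second molecule.

The fallback avoids the anion and makes over-acylation the aim. It sets out from 2 and comes back at 4.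
- Excess 3 with Et3N and catalytic DMAP in CH2Cl2 carries 2 through to dimethyl (4,6-dibromopyridazin-3-yl)imidodicarbonate F11.
- Brief methanolysis (catalytic K2CO3, MeOH, 0 °C) removes one methoxycarbonyl group. It stops there because the resulting carbamate is far less electrophilic, and this gives 4.

**Further compounds**

F1 | step 4 | methyl (6-bromopyridazin-3-yl)carbamate | COC(=O)Nc1ccc(Br)nn1
F2 | step 4 | methyl but-3-yn-1-yl(6-bromopyridazin-3-yl)carbamate | COC(=O)N(CCC#C)c1ccc(Br)nn1
F3 | step 4 | monobromo bridged adduct: 4-bromo-2,3-diazabicyclo[2.2.2]octa-2,5,7-triene bearing an N(CO2Me)–CH2–CH2 bridge from C1 to C7 (racemic, transient) | COC(=O)N1CCC2=CC3(Br)C=CC12N=N3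
F4 | step 4 | methyl 5-bromoindoline-1-carboxylate | COC(=O)N1CCc2cc(Br)ccc21
F5 | step 4 | potassium 5-bromoindoline-1-carboxylate | [K+].[O-]C(=O)N1CCc2cc(Br)ccc21
F6 | step 4 | 5-bromoindoline | Brc1ccc2c(c1)CCN2
F7 | step 3 | 2-(but-3-yn-1-yl)isoindoline-1,3-dione | C#CCCN1C(=O)c2ccccc2C1=O
F8 | step 3 | but-3-yn-1-amine | C#CCCN
F9 | step 3 | 6-bromo-N-(but-3-yn-1-yl)pyridazin-3-amine | C#CCCNc1ccc(Br)nn1
F10 | step 3 | 4,6-dibromo-N-(but-3-yn-1-yl)pyridazin-3-amine | C#CCCNc1nnc(Br)cc1Br
F11 | step 2 | dimethyl (4,6-dibromopyridazin-3-yl)imidodicarbonate | COC(=O)N(C(=O)OC)c1nnc(Br)cc1Br
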